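(All runs are calculated on assumed constants; noise was put on by code.)

The south-east flask has gone slow. This note is for whoever takes it over at 20 h.

common to all: E 0.20 M
- south-east: L 0.22 M; the very flask that is asked about, followed so far
- north-west: L 0.44 M; run made earlier
- flask: L 0.220 M; time 20 h
south-east run (percent of the E charged): time / h: J / % = 1.00: 7.8; 3.00: 12.7; 6.00: 15.0; 8.00: 16.0; 12.0: 18.4; 15.0: 15.4

north-west run (percent of the E charged): time / min: J / % = 1.50: 0.1; 5.00: 0; 8.00: 2.6; 12.0: 3.5; 20.0: 4.8; 25.0: 8.1

(scatter of a reading: 1 percentage point)
- J, in percent of the E first charged, at 20 h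
- what to do for the largest gain in J; "none" if nothing gains more than 2 percentage points (ochre / blue / amber / teal / none)
- J present, with what was taken out counted in, in percent of the E first charged, after blue
- J present, with what was taken out counted in, in percent of the E first charged, after amber
- ochre: at 20 h add L, 50.0% of the amount charged, then wait 6.0 h
- blue: at 20 h add E, 50.0% of the amount charged, then wait 6.0 h
- amber: at 20 h take out 90% of the J then present, then wait 6.0 h
- teal: change nothing and wait 6.0 h more
- removed J is counted in
- on the list of suspects stand: E + L -> X; L + J -> G; L -> Q; E <-> D; L + X -> J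
- additions bring no volume worth counting

The readings at 8.00 h, 12.0 h and 15.0 h are 16.0%, 18.4% and 15.4%. I see no trend in them, so I take their mean, 16.6%, as the J you will find, with blue and amber leaving it there. The one suspect step that makes J is L + X -> J, and I take the stall to mean that cL is near zero.

I count turnovers. Two L build a J, but L has other suspect paths. So I use the price, the L charged per J made: 6.63. Fresh L should buy J at that price. Ochre's dose of 0.110 M should then give 8.3 percentage points, more than the 2 points that counts. Blue, amber and teal add no L, so leave E alone, leave J in, and expect nothing from waiting.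

The forecast says 17.5% (15% to 20%), ochre as the best move, 17.8% after blue and 18% after amber. Its ground: “Only fresh L can turn X into J.” We name the same move, but it reckons about 20 more points from ochre where I reckon 8.3 points.

The flask gives 15.6% at 20 h, by these steps:

    E + L → X (k = 4.77 × 10⁻⁴ M⁻¹ s⁻¹)
    L + J → G (k = 2.86 × 10⁻⁴ M⁻¹ s⁻¹)
    L → Q (k = 1.28 × 10⁻⁴ s⁻¹)
    E ⇌ D (K = 0.331, k = 0.00225 s⁻¹)
    L + X → J (k = 0.00206 M⁻¹ s⁻¹)

L is the limiting reagent: 0% of its charge is free at 20.0 h, while 53.1% of the E is free. Ochre gains 8.7 points, and the price put it at 8.3 points. Blue and amber stay at 15.6% and 15.6%. The neighbour flask with 0.50 M of E has the same L, so the price puts its J at 6.64% of its E. That flask gives 8.08%.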